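The runs were generated by integration with made-up constants; scatter was added.

- Each target I make sets two acids loose: one leaves the protonated nucleophile to free the nucleophile, and one comes from the coupling. If free base takes both, a target costs two equivalents of it.

| flask | electrophile | free base | protonated nucleophile | temperature | remark | time |
|---|---|---|---|---|---|---|
| dawn | 20 mM (in portions, 4) | 22 mM | 9.5 mM | 20 °C | run made earlier; portions every 20 min |  |
| dusk | 20 mM (in portions, 4) | 22 mM | 14 mM | 31 °C | run made earlier; portions every 20 min |  |
| spring | 20 mM (in portions, 4) | 11 mM | 19 mM | 20 °C | run made earlier; portions every 20 min |  |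
| cedar | 20 mM (in portions, 4) | 22.0 mM | 19.0 mM | 25 °C | the portions of electrophile follow each other after 20 min, the first at the start | 80 min |
| alder | 20 mM | 22.0 mM | 19.0 mM | 25 °C | everything together at the start | 80 min |

| run | time / min | target / % | electrophile / % |
|---|---|---|---|
| dawn | 10.0 | 3.1 | 20.5 |
| dawn | 20.0 | 7.4 | 16.8 |
| dawn | 30.0 | 14.1 | 33.7 |
| dawn | 40.0 | 17.1 | 32.0 |
| dawn | 50.0 | 23.0 | 48.3 |
| dawn | 60.0 | 28.6 | 42.9 |
| dusk | 10.0 | 11.8 | 14.3 |
| dusk | 20.0 | 19.0 | 7.1 |
| dusk | 30.0 | 30.3 | 17.6 |
| dusk | 40.0 | 35.8 | 12.0 |
| dusk | 50.0 | 45.9 | 26.8 |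
| dusk | 60.0 | 51.1 | 18.1 |
| spring | 12.0 | 5.4 | 17.1 |
| spring | 25.0 | 11.2 | 33.7 |
| spring | 40.0 | 18.4 | 25.0 |
| spring | 50.0 | 24.6 | 40.0 |
| spring | 60.0 | 27.9 | 32.9 |

(standard deviation of a reading: 1 percentage point)

- amounts and yields of acid set free count idle adduct too
- on the list of suspects stand: electrophile + acid set free <-> idle adduct; nucleophile + acid set free <-> protonated nucleophile; electrophile + nucleophile -> acid set free + target; acid set free -> by-product carried off; acid set free + free base <-> salt of the base

* which of the two ends with the higher amount of target, in percent of the electrophile charged ("neither" if they lie within 2 percentage points) (cedar / alder / neither)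
* target at the end, in percent of the electrophile charged, cedar
* target at the end, in percent of the electrophile charged, alder

- From above, the loose bound was 95.0%, the protonated nucleophile charged against the electrophile charged.
- To tighten it, I froze free acid, by-product and free nucleophile at zero. Then 2·[target] = [salt of the base] + [idle adduct].
- With [idle adduct] at zero too, and free base as limiting reagent, target stood at 55.0%. This is my two-acid line, the free base charge divided by two, then by the electrophile charge.
- That floor needs the base spent by the end. The dusk run, at 31 °C, read 51.1% at 60.0 min. For 25 °C this stayed my assumption.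
- The spring run read 27.9% at 60.0 min, against its own line of 27.5%. About 14 percentage points of the 75.0% then charged was missing from the readings, so idle adduct had to count.
- For the roof, I let idle adduct take every electrophile that was not target. That gave 70.0%, the free base and electrophile charges summed, then spread over 3 electrophile charges.
- Over the 80 min, cedar had on average 62.5% of its electrophile added, less than alder. So I placed alder higher in the bracket.
- The forecast said alder, with cedar at 53% (45% to 62%) and alder at 61% (52% to 72%), on the ground that “base caps target near 11 mM”. Its cedar value lay below my floor, and its alder value lay inside the bracket.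
- Cedar ended at 58.5% and alder at 64.1%, so alder gave more. At 80.0 min, idle adduct stood at 11.5% in cedar and 13.8% in alder.

    electrophile + acid set free ⇌ idle adduct, settled at all times (K = 400 L mol⁻¹, ΔH = −1.00 kJ mol⁻¹)
    nucleophile + acid set free ⇌ protonated nucleophile, settled at all times (K = 3100 L mol⁻¹, ΔH = −47.0 kJ mol⁻¹)
    electrophile + nucleophile → acid set free + target (k = 5.70 L mol⁻¹ min⁻¹, Ea = 61.0 kJ mol⁻¹)
    acid set free → by-product carried off (k = 0.00590 min⁻¹, Ea = 97.0 kJ mol⁻¹)
    acid set free + free base ⇌ salt of the base (K = 1.10 × 10⁶ L mol⁻¹, k = 120 L mol⁻¹ min⁻¹, Ea = 48.0 kJ mol⁻¹, ΔH = −50.0 kJ mol⁻¹)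
    (constants at 25 °C)

- I then took cedar with 13 mM of free base. Its two-acid line fell to 32.5% and its roof to 55.0%. That flask ended at 45.8%, with idle adduct at 22.8%.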